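**Retrosynthetic overview**

1. The target, the linear (−)-epicatechin tetramer with three 4β→8 bonds, comes from its heptadeca-O-benzyl ether by global hydrogenolysis. The three lower epicatechin units (nine rings) are taken intact from (−)-epicatechin as a benzylated 4β→8 trimer with a free C8 on ring D (the phloroglucinol ring of the second unit of the target).
2. Key disconnection: both aryl bonds of C4 in ring C of the top unit, C4–C4a (to ring A) and C4–C8 (to ring D), giving an open-chain (2S,3R) aryl ether acetal plus the trimer. Enabling feature: C4 is a diarylmethine between two phloroglucinol-type carbons, C4a (ortho to O1 on ring A) and C8 of ring D. At the acetal oxidation level it is a 1,1-dielectrophile, and after the first arylation its cation is the O-alkylated ortho-quinone methide O1=C8a–C4a=C4 of ring A.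
3. Open-chain precursor: C2–C3 and both stereocentres by an Evans syn glycolate aldol; O1–C8a by palladium-catalysed C–O coupling with retention at C2; C4 brought to the dimethyl acetal.
4. Trimer: benzylation of (−)-epicatechin, DDQ activation of C4, two TMSOTf-mediated 4β→8 couplings.
5. Ring order: all rings of the three lower units and arene rings A and B of the top unit exist from the start; ring C of the top unit is the only ring made and is closed last, in the operation that also forms the third interflavan bond.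

Key step: step 13

Assumption: TMSOTf is used sub-stoichiometrically (as a catalyst) in steps 3, 4 and 13, and each flavan nucleophile is taken to react at C8 of its upper-terminal phloroglucinol ring, the usual site for benzylated flavan-3-ols.

**Route**

Step 1
Reactants: 1 (−)-epicatechin
Product: 2 5,7,3',4'-tetra-O-benzyl-(−)-epicatechin (3-OH free)
Conditions: BnBr (4.4 equiv), K2CO3, DMF, 0 °C → rt
Reagents that add atoms: benzyl bromide, BrCc1ccccc1
Why: Williamson etherification, in which the four phenols (far more acidic than the secondary 3-OH) are alkylated under carbonate base, leaving O3 free and both stereocentres untouched.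

Step 2
Reactants: 2 5,7,3',4'-tetra-O-benzyl-(−)-epicatechin
Product: 3 4β-(2-ethoxyethoxy)-5,7,3',4'-tetra-O-benzyl-(−)-epicatechin (2,3-cis-3,4-trans, 3-OH free)
Conditions: DDQ (2 equiv), 2-ethoxyethanol (5 equiv), CH2Cl2, rt
Reagents that add atoms: 2-ethoxyethanol, CCOCCO
Why: DDQ benzylic oxidation (hydride abstraction at C4, activated by the ortho and para oxygens of ring A) should give the C4 cation, which the alcohol traps anti to the axial C3 hydroxyl to set the 4β (3,4-trans) ether.

Step 3
Reactants: 3 4β-(2-ethoxyethoxy)-5,7,3',4'-tetra-O-benzyl-(−)-epicatechin; 2 5,7,3',4'-tetra-O-benzyl-(−)-epicatechin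
Product: 4 octa-O-benzyl-epicatechin-(4β→8)-epicatechin (benzylated dimer with eight phenols benzylated and both 3-OH free)
Conditions: TMSOTf (0.2 equiv), 2 (3 equiv), CH2Cl2, −78 °C; Et3N quench
Reagents that add atoms: none
Why: Lewis-acid-mediated Friedel–Crafts (SN1) interflavan coupling, in which TMSOTf ionises the C4 ether and C8 of excess 2 attacks the cation anti to the C3 oxygen, setting the 4β→8 (3,4-trans) bond.

Step 4
Reactants: 4 octa-O-benzyl-epicatechin-(4β→8)-epicatechin; 3 4β-(2-ethoxyethoxy)-5,7,3',4'-tetra-O-benzyl-(−)-epicatechin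
Product: 5 dodeca-O-benzyl-epicatechin-(4β→8)-epicatechin-(4β→8)-epicatechin (benzylated trimer with twelve phenols benzylated and three 3-OH free)
Conditions: TMSOTf (0.2 equiv), 4 (1.5 equiv), CH2Cl2, −78 °C; Et3N quench
Reagents that add atoms: none
Why: the same Friedel–Crafts-type coupling, with C8 of the upper-terminal unit of 4 as nucleophile and attack anti to the C3 oxygen of the cation giving the second 4β→8 bond.

Step 5
Reactants: 6 (S)-4-benzyl-1,3-oxazolidin-2-one; 7 (benzyloxy)acetyl chloride
Product: 9 (S)-4-benzyl-3-[(benzyloxy)acetyl]-1,3-oxazolidin-2-one, via lithium oxazolidinide 8 (not isolated)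
Conditions: n-BuLi (1.0 equiv), THF, −78 °C; then 7, −78 → 0 °C
Reagents that add atoms: none
Why: N-acylation (nucleophilic acyl substitution) of the lithiated auxiliary by the acid chloride, with no new stereocentre.

Step 6
Reactants: 9 (S)-4-benzyl-3-[(benzyloxy)acetyl]-1,3-oxazolidin-2-one; 10 3,4-bis(benzyloxy)benzaldehyde
Product: 13 (S)-4-benzyl-3-[(2S,3R)-2-(benzyloxy)-3-[3,4-bis(benzyloxy)phenyl]-3-hydroxypropanoyl]-1,3-oxazolidin-2-one, via Z-boron enolate 11 (not isolated), via boron aldolate 12 (not isolated)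
Conditions: Bu2BOTf (1.2 equiv), iPr2NEt (1.4 equiv), CH2Cl2, −78 → 0 °C; 10, −78 → 0 °C; then pH 7 buffer, MeOH, H2O2, 0 °C
Reagents that add atoms: none
Why: Evans syn glycolate aldol, in which the Z-boron enolate reacts through a closed chair transition state on the enolate face away from the auxiliary benzyl group, setting the glycolate carbon (S, the future flavan C3) and the carbinol carbon (R, the future flavan C2) as the syn pair.

Step 7
Reactants: 13 the syn aldol adduct
Product: 14 (1R,2R)-2-(benzyloxy)-1-[3,4-bis(benzyloxy)phenyl]propane-1,3-diol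
Conditions: LiBH4, MeOH (1 equiv), THF, 0 °C
Reagents that add atoms: none
Why: reductive cleavage of the imide (hydride reduction of the exocyclic acyl group) should release the 1,3-diol and the auxiliary without touching either stereocentre.

Step 8
Reactants: 14 (1R,2R)-2-(benzyloxy)-1-[3,4-bis(benzyloxy)phenyl]propane-1,3-diol
Product: 15 (1R,2R)-2-(benzyloxy)-1-[3,4-bis(benzyloxy)phenyl]-3-[(triisopropylsilyl)oxy]propan-1-ol
Conditions: TIPSCl (1.1 equiv), imidazole, DMAP (cat.), CH2Cl2, 0 °C → rt
Reagents that add atoms: triisopropylsilyl chloride, CC(C)[Si](Cl)(C(C)C)C(C)C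
Why: selective silylation of the primary hydroxyl by a bulky silyl chloride, leaving the hindered benzylic hydroxyl free and giving a silyl ether that should not migrate under the carbonate base of the next step.

Step 9
Reactants: 15 (1R,2R)-2-(benzyloxy)-1-[3,4-bis(benzyloxy)phenyl]-3-[(triisopropylsilyl)oxy]propan-1-ol; 16 1,3-bis(benzyloxy)-5-bromobenzene
Product: 17 [(2R,3R)-2-(benzyloxy)-3-[3,4-bis(benzyloxy)phenyl]-3-[3,5-bis(benzyloxy)phenoxy]propoxy]triisopropylsilane
Conditions: [Pd(C3H5)Cl]2 (2 mol %), RockPhos (5 mol %), Cs2CO3, 16 (1.5 equiv), toluene, 90 °C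
Reagents that add atoms: none
Why: palladium-catalysed C–O cross-coupling (Buchwald–Hartwig-type etherification) of the secondary alcohol with the aryl bromide forms O1–C8a at the aryl carbon, so the carbinol C–O bond is never broken and the configuration of the future C2 is retained, while the bulky biaryl phosphine favours reductive elimination over β-hydride elimination.

Step 10
Reactants: 17 the silyl-protected aryl ether
Product: 18 (2R,3R)-2-(benzyloxy)-3-[3,4-bis(benzyloxy)phenyl]-3-[3,5-bis(benzyloxy)phenoxy]propan-1-ol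
Conditions: TBAF (1.2 equiv), THF, 0 °C → rt
Reagents that add atoms: none
Why: fluoride-mediated desilylation of the primary silyl ether, to which benzyl and aryl ethers are inert.

Step 11
Reactants: 18 (2R,3R)-2-(benzyloxy)-3-[3,4-bis(benzyloxy)phenyl]-3-[3,5-bis(benzyloxy)phenoxy]propan-1-ol
Product: 19 (2S,3R)-2-(benzyloxy)-3-[3,4-bis(benzyloxy)phenyl]-3-[3,5-bis(benzyloxy)phenoxy]propanal
Conditions: Dess–Martin periodinane (1.3 equiv), CH2Cl2, 0 °C → rt; used crude
Reagents that add atoms: none
Why: Dess–Martin oxidation of the primary alcohol under base-free conditions, chosen to avoid epimerisation of the α-alkoxy centre and β-elimination of the aryloxide.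

Step 12
Reactants: 19 (2S,3R)-2-(benzyloxy)-3-[3,4-bis(benzyloxy)phenyl]-3-[3,5-bis(benzyloxy)phenoxy]propanal
Product: 20 (2S,3R)-2-(benzyloxy)-3-[3,4-bis(benzyloxy)phenyl]-3-[3,5-bis(benzyloxy)phenoxy]propanal dimethyl acetal
Conditions: HC(OMe)3, PPTS (cat.), MeOH, rt
Reagents that add atoms: trimethyl orthoformate, COC(OC)OC
Why: acid-catalysed acetalisation under mild pyridinium catalysis should leave the benzylic aryl ether intact and give a configurationally stable, storable form of the aldehyde.

Step 13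
Reactants: 20 the (2S,3R) aryl ether dimethyl acetal; 5 dodeca-O-benzyl-epicatechin-(4β→8)-epicatechin-(4β→8)-epicatechin
Product: 22 heptadeca-O-benzyl epicatechin-(4β→8) tetramer, via 4-methoxyflavan 21 (not isolated)
Conditions: TMSOTf (0.3 equiv), 5 (1.5 equiv), 4 Å MS, CH2Cl2 (0.02 M), −78 → −40 °C; Et3N quench
Reagents that add atoms: none
Why: Proposed new method: TMSOTf should ionise the acetal of 20 to a methoxy-oxocarbenium ion at C4, which the tethered 3,5-bis(benzyloxy)phenoxy ring attacks through the carbon ortho to O1 (intramolecular Friedel–Crafts alkylation, 6-exo-trig at the oxocarbenium carbon and 6-endo for the arene π bond, forming C4–C4a and closing ring C to give 21); a second ionisation of 21 gives the C4 benzylic cation, the O-alkylated ortho-quinone methide O1=C8a–C4a=C4 of ring A, which C8 of ring D of trimer 5 captures to form the interflavan bond. The closest known reaction types are the Lewis-acid cyclisation of 3-aryloxypropanal acetals to 4-alkoxychromans and the TMSOTf-mediated C4–C8 coupling of 4-alkoxyflavan-3-ols with benzylated flavan-3-ols; the new element is their merger into one unsymmetrical double Friedel–Crafts (Baeyer-type) diarylation of a single carbon. C2 and C3 are carried unchanged from 20, and the only new stereocentre, C4, is controlled by the ring just formed: in the half-chair cation the C2 aryl group is equatorial and the C3 benzyloxy group axial, so the arene should add to the opposite face and give the 3,4-trans (4β) bond, as is general for 2,3-cis flavan-4-yl cations, while the C4 configuration of 21 is irrelevant because ionisation erases it. The step needs ring closure to precede intermolecular capture, which the tether should secure (six-membered closure onto a phloroglucinol-type ring with two equivalent ortho positions, at high dilution, against the hindered C8 of 5), and it needs C8 over C6 selectivity in 5, the normal preference of benzylated flavan nucleophiles. The excess of 5 should limit a second alkylation on the newly formed ring A.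

Step 14
Reactants: 22 heptadeca-O-benzyl epicatechin-(4β→8) tetramer
Product: 23 epicatechin-(4β→8)-epicatechin-(4β→8)-epicatechin-(4β→8)-epicatechin (the target tetramer)
Conditions: H2 (1 atm), Pd(OH)2/C, THF/MeOH/H2O, rt
Reagents that add atoms: none
Why: heterogeneous hydrogenolysis of all seventeen benzyl ethers (sixteen aryl, one alkyl) under neutral conditions should leave the acid-labile interflavan bonds, the O1–C2 bonds and every stereocentre untouched.

**Compound list**

1 | (−)-epicatechin, (2R,3R) | Oc1cc(O)c2c(c1)O[C@H](c1ccc(O)c(O)c1)[C@H](O)C2 | starting material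
2 | 5,7,3',4'-tetra-O-benzyl-(−)-epicatechin | c1(OCc3ccccc3)cc(OCc3ccccc3)c2c(c1)O[C@H](c1ccc(OCc3ccccc3)c(OCc3ccccc3)c1)[C@H](O)C2 | intermediate
3 | 4β-(2-ethoxyethoxy)-5,7,3',4'-tetra-O-benzyl-(−)-epicatechin (2,3-cis-3,4-trans) | c1(OCc3ccccc3)cc(OCc3ccccc3)c2c(c1)O[C@H](c1ccc(OCc3ccccc3)c(OCc3ccccc3)c1)[C@H](O)[C@H]2OCCOCC | intermediate
4 | octa-O-benzyl-epicatechin-(4β→8)-epicatechin (benzylated dimer, both 3-OH free) | c1(OCc3ccccc3)cc(OCc3ccccc3)c2c(c1)O[C@H](c1ccc(OCc3ccccc3)c(OCc3ccccc3)c1)[C@H](O)[C@H]2c1c(OCc3ccccc3)cc(OCc3ccccc3)c2c1O[C@H](c1ccc(OCc3ccccc3)c(OCc3ccccc3)c1)[C@H](O)C2 | intermediate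
5 | dodeca-O-benzyl-epicatechin-(4β→8)-epicatechin-(4β→8)-epicatechin (benzylated trimer, three 3-OH free) | c1(OCc3ccccc3)cc(OCc3ccccc3)c2c(c1)O[C@H](c1ccc(OCc3ccccc3)c(OCc3ccccc3)c1)[C@H](O)[C@H]2c1c(OCc3ccccc3)cc(OCc3ccccc3)c2c1O[C@H](c1ccc(OCc3ccccc3)c(OCc3ccccc3)c1)[C@H](O)[C@H]2c1c(OCc3ccccc3)cc(OCc3ccccc3)c2c1O[C@H](c1ccc(OCc3ccccc3)c(OCc3ccccc3)c1)[C@H](O)C2 | intermediate
6 | (S)-4-benzyl-1,3-oxazolidin-2-one | O=C1OC[C@H](Cc2ccccc2)N1 | starting material
7 | (benzyloxy)acetyl chloride | O=C(Cl)COCc1ccccc1 | starting material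
8 | lithium salt of (S)-4-benzyl-1,3-oxazolidin-2-one | [Li+].O=C1OC[C@H](Cc2ccccc2)[N-]1 | intermediate (not isolated)
9 | (S)-4-benzyl-3-[(benzyloxy)acetyl]-1,3-oxazolidin-2-one | O=C(COCc1ccccc1)N1C(=O)OC[C@@H]1Cc1ccccc1 | intermediate
10 | 3,4-bis(benzyloxy)benzaldehyde | O=Cc1ccc(OCc2ccccc2)c(OCc2ccccc2)c1 | starting material
11 | Z-dibutylboron enolate of 9 | CCCCB(CCCC)O/C(=C\OCc1ccccc1)N1C(=O)OC[C@@H]1Cc1ccccc1 | intermediate (not isolated)
12 | O-dibutylboryl aldolate of 13 | CCCCB(CCCC)O[C@H](c1ccc(OCc3ccccc3)c(OCc3ccccc3)c1)[C@H](OCc3ccccc3)C(=O)N1C(=O)OC[C@@H]1Cc1ccccc1 | intermediate (not isolated)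
13 | (S)-4-benzyl-3-[(2S,3R)-2-(benzyloxy)-3-[3,4-bis(benzyloxy)phenyl]-3-hydroxypropanoyl]-1,3-oxazolidin-2-one | O[C@H](c1ccc(OCc3ccccc3)c(OCc3ccccc3)c1)[C@H](OCc3ccccc3)C(=O)N1C(=O)OC[C@@H]1Cc1ccccc1 | intermediate
14 | (1R,2R)-2-(benzyloxy)-1-[3,4-bis(benzyloxy)phenyl]propane-1,3-diol | O[C@H](c1ccc(OCc3ccccc3)c(OCc3ccccc3)c1)[C@H](OCc3ccccc3)CO | intermediate
15 | (1R,2R)-2-(benzyloxy)-1-[3,4-bis(benzyloxy)phenyl]-3-[(triisopropylsilyl)oxy]propan-1-ol | O[C@H](c1ccc(OCc3ccccc3)c(OCc3ccccc3)c1)[C@H](OCc3ccccc3)CO[Si](C(C)C)(C(C)C)C(C)C | intermediate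
16 | 1,3-bis(benzyloxy)-5-bromobenzene | Brc1cc(OCc2ccccc2)cc(OCc2ccccc2)c1 | starting material
17 | [(2R,3R)-2-(benzyloxy)-3-[3,4-bis(benzyloxy)phenyl]-3-[3,5-bis(benzyloxy)phenoxy]propoxy]triisopropylsilane | c1(OCc3ccccc3)cc(OCc3ccccc3)cc(c1)O[C@H](c1ccc(OCc3ccccc3)c(OCc3ccccc3)c1)[C@H](OCc3ccccc3)CO[Si](C(C)C)(C(C)C)C(C)C | intermediate
18 | (2R,3R)-2-(benzyloxy)-3-[3,4-bis(benzyloxy)phenyl]-3-[3,5-bis(benzyloxy)phenoxy]propan-1-ol | c1(OCc3ccccc3)cc(OCc3ccccc3)cc(c1)O[C@H](c1ccc(OCc3ccccc3)c(OCc3ccccc3)c1)[C@H](OCc3ccccc3)CO | intermediate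
19 | (2S,3R)-2-(benzyloxy)-3-[3,4-bis(benzyloxy)phenyl]-3-[3,5-bis(benzyloxy)phenoxy]propanal | c1(OCc3ccccc3)cc(OCc3ccccc3)cc(c1)O[C@H](c1ccc(OCc3ccccc3)c(OCc3ccccc3)c1)[C@H](OCc3ccccc3)C=O | intermediate
20 | (2S,3R)-2-(benzyloxy)-3-[3,4-bis(benzyloxy)phenyl]-3-[3,5-bis(benzyloxy)phenoxy]propanal dimethyl acetal | c1(OCc3ccccc3)cc(OCc3ccccc3)cc(c1)O[C@H](c1ccc(OCc3ccccc3)c(OCc3ccccc3)c1)[C@H](OCc3ccccc3)C(OC)OC | intermediate
21 | 4-methoxy-3,5,7,3',4'-penta-O-benzyl-epicatechin, (2R,3R)-2,3-cis, both C4 epimers | c1(OCc3ccccc3)cc(OCc3ccccc3)c2c(c1)O[C@H](c1ccc(OCc3ccccc3)c(OCc3ccccc3)c1)[C@H](OCc3ccccc3)C2OC | intermediate (not isolated)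
22 | heptadeca-O-benzyl-epicatechin-(4β→8)-epicatechin-(4β→8)-epicatechin-(4β→8)-epicatechin (sixteen phenols and O3 of the top unit benzylated, three lower 3-OH free, every unit 2,3-cis, every interflavan bond 4β→8) | c1(OCc3ccccc3)cc(OCc3ccccc3)c2c(c1)O[C@H](c1ccc(OCc3ccccc3)c(OCc3ccccc3)c1)[C@H](OCc3ccccc3)[C@H]2c1c(OCc3ccccc3)cc(OCc3ccccc3)c2c1O[C@H](c1ccc(OCc3ccccc3)c(OCc3ccccc3)c1)[C@H](O)[C@H]2c1c(OCc3ccccc3)cc(OCc3ccccc3)c2c1O[C@H](c1ccc(OCc3ccccc3)c(OCc3ccccc3)c1)[C@H](O)[C@H]2c1c(OCc3ccccc3)cc(OCc3ccccc3)c2c1O[C@H](c1ccc(OCc3ccccc3)c(OCc3ccccc3)c1)[C@H](O)C2 | intermediate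
23 | epicatechin-(4β→8)-epicatechin-(4β→8)-epicatechin-(4β→8)-epicatechin, the linear (−)-epicatechin tetramer | Oc1cc(O)c2c(c1)O[C@H](c1ccc(O)c(O)c1)[C@H](O)[C@H]2c1c(O)cc(O)c2c1O[C@H](c1ccc(O)c(O)c1)[C@H](O)[C@H]2c1c(O)cc(O)c2c1O[C@H](c1ccc(O)c(O)c1)[C@H](O)[C@H]2c1c(O)cc(O)c2c1O[C@H](c1ccc(O)c(O)c1)[C@H](O)C2 | target

**Totals and risks**

Total step count: 14. Longest linear sequence: 10 steps (steps 5 to 14); the trimer branch (steps 1 to 4) joins at step 13.

Steps most likely to fail:

1. Step 13 (proposed method). Process at risk: capture of the open-chain oxocarbenium ion by the trimer before ring closure, so that C4 would be set without the control of the ring, together with self-alkylation of the cyclised electrophile and ionisation of the benzylic C2–O1 bond of the open-chain ether. Fallback, using only known reaction types: the cascade is given up and its two events are run as separate operations. Setting out from 20, the acetal alone is cyclised with BF3·OEt2 (0.2 equiv) in CH2Cl2 at −78 °C (Lewis-acid cyclisation of a 3-aryloxypropanal acetal to a 4-alkoxychroman) and 4-methoxyflavan 21 is isolated. Compound 21 is then used as a conventional 4-alkoxyflavan electrophile with 5 under TMSOTf at −78 °C, which comes back to the route at 22. No new compound arises (F0).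

2. Step 9. Process at risk: β-hydride elimination from the palladium alkoxide of the hindered benzylic alcohol (oxidation of the alcohol, reduction of the aryl bromide), or no coupling for steric reasons. Fallback: the ether is made by substitution at carbon with inversion instead of coupling at the arene. Setting out from 15, Dess–Martin oxidation gives (R)-2-(benzyloxy)-1-[3,4-bis(benzyloxy)phenyl]-3-[(triisopropylsilyl)oxy]propan-1-one F1. Chelation-controlled reduction with Zn(BH4)2 (Et2O, −20 °C) should give the anti alcohol (1S,2R)-2-(benzyloxy)-1-[3,4-bis(benzyloxy)phenyl]-3-[(triisopropylsilyl)oxy]propan-1-ol F2. Mitsunobu etherification of F2 with commercial 3,5-bis(benzyloxy)phenol (PPh3, DIAD, toluene, 0 °C) inverts the benzylic centre and comes back to the route at 17.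

3. Step 4. Process at risk: loss of chain-length control, since the trimer formed and the electrophile itself are also nucleophiles, so over-alkylation and self-condensation compete, and the excess nucleophile here is a valuable dimer. Fallback: the roles are reversed so that the cheap monomer can be used in large excess. Setting out from 4, DDQ oxidation with 2-ethoxyethanol at the one remaining flavan C4 methylene (C4 of the lower unit) should give the dimeric electrophile 4β-(2-ethoxyethoxy)-octa-O-benzyl-epicatechin-(4β→8)-epicatechin F3, with the ether on the lower unit. TMSOTf-mediated coupling of F3 with a large excess of monomer 2 comes back to the route at 5.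

**Further compounds**

F0 | step 13 | none | none
F1 | step 9 | (R)-2-(benzyloxy)-1-[3,4-bis(benzyloxy)phenyl]-3-[(triisopropylsilyl)oxy]propan-1-one | O=C(c1ccc(OCc3ccccc3)c(OCc3ccccc3)c1)[C@H](OCc3ccccc3)CO[Si](C(C)C)(C(C)C)C(C)C
F2 | step 9 | (1S,2R)-2-(benzyloxy)-1-[3,4-bis(benzyloxy)phenyl]-3-[(triisopropylsilyl)oxy]propan-1-ol | O[C@@H](c1ccc(OCc3ccccc3)c(OCc3ccccc3)c1)[C@H](OCc3ccccc3)CO[Si](C(C)C)(C(C)C)C(C)C
F3 | step 4 | 4β-(2-ethoxyethoxy)-octa-O-benzyl-epicatechin-(4β→8)-epicatechin (ether at C4 of the lower unit) | c1(OCc3ccccc3)cc(OCc3ccccc3)c2c(c1)O[C@H](c1ccc(OCc3ccccc3)c(OCc3ccccc3)c1)[C@H](O)[C@H]2c1c(OCc3ccccc3)cc(OCc3ccccc3)c2c1O[C@H](c1ccc(OCc3ccccc3)c(OCc3ccccc3)c1)[C@H](O)[C@H]2OCCOCC
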